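Readings and results stem from a simulated flask on assumed constants.

Millimolar per hour, not percent per hour, is the unit to watch in a repeat of this flask.

- epsilon: left-handed substrate 0.075 M; right-handed substrate 0.075 M; gas 9 mM (held); precatalyst 0.50 mM; run made earlier
- flask: left-handed substrate 0.050 M; gas 9.0 mM (held); precatalyst 0.50 mM; right-handed substrate 0.050 M; time 15 h

epsilon run (percent of the left-handed substrate and right-handed substrate together charged)

| time / h | left-handed product / % | right-handed product / % | left-handed substrate / % |
|---|---|---|---|
| 0.250 | 0.3 | 0.1 | 49.1 |
| 0.417 | 1.2 | 1.0 | 48.5 |
| 0.667 | 1.6 | 0.9 | 47.5 |
| 1.00 | 2.6 | 0.6 | 46.9 |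
| 2.00 | 5.5 | 1.4 | 45.1 |
| 3.00 | 7.6 | 2.5 | 40.7 |

(each reading ± 0.5 percentage points)

- coupling partner is single-handed; left-handed substrate and right-handed substrate are mirror images of each other, charged as a racemate, each of them at the stated concentration
- the numbers in the tables scatter with a standard deviation of 0.5 percentage points
- at the start none of the gas is in solution
- an excess is the difference of the two amounts in percent of their sum
- an excess is below zero if the other one leads
- the handed part of coupling partner does not stay in what it makes, so the products of the two hands are mirror images too

1. left-handed product and right-handed product together, in percent of the left-handed substrate and right-handed substrate charged together, at 15 h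
2. excess of left-handed product over right-handed product in the product at 15 h
3. whether the exchange between left-handed substrate and right-handed substrate keeps pace with the reaction: how far the product's excess at 15 h gets from its value without exchange to its value with instant exchange (above 80% keeps pace, below 20% hardly takes part, else lags behind)

In the epsilon run the two products together climb in a straight line with no visible lag, although none of the gas is in solution at the start. I read this as a reaction that takes the coupling partner, which I take to be the dissolved gas, about as fast as it arrives. Gas uptake would then be the rate-limiting step, and the rate would be pseudo-zero-order in substrate. The 3.00 h readings give F = 5.05 mM h⁻¹, the feed, meaning the product made per litre and hour. Integrating a constant rate gives product = F·t.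

The flask has the same saturation, 9.0 mM, but less substrate, so I expect its percent to climb faster. The 100 mM of substrate charged covers F·t, so I commit to 75.8% at 15 h.

The forecast differs from my reckoning in the yield: it gives 42%, with an excess of 48.5% and an exchange that lags behind, on the ground that “the percentages carry over to the flask”.

The flask gives 73.4% with an excess of 26.0%, and the exchange hardly takes part, getting 4.6% of the way.

    left-handed substrate + racemization catalyst ⇌ right-handed substrate + racemization catalyst, rate k1*[racemization catalyst]*[left-handed substrate] forward; the back reaction follows from the equilibrium constant (k = 1.73 M⁻¹ min⁻¹)
    coupling partner + precatalyst → racemization catalyst + spent reagent (k = 0.431 M⁻¹ min⁻¹)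
    coupling partner + left-handed substrate → left-handed product (k = 4.47 M⁻¹ min⁻¹)
    coupling partner + right-handed substrate → right-handed product (k = 1.45 M⁻¹ min⁻¹)
    2 racemization catalyst → spent catalyst (k = 1.79 M⁻¹ min⁻¹)
    gas ⇌ coupling partner, rate k6*(csat - [coupling partner]) (kL = 0.00992 min⁻¹)

At 15.0 h the flask holds 0.00136 M of coupling partner, still below saturation. At 7.50 h, F·t gives 37.9%, and the flask holds 37.9% of the two products. The neighbour flask with 8.5 × 10⁻⁴ M of precatalyst has the same substrate and gas, so F·t again gives 75.8%, and it reaches 73.4%.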